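**Retrosynthetic overview**
1. The azepanone (seven-membered ring) is closed last, by acid-mediated N-acyliminium formation between the lactam N–H and a side-chain aldehyde with Et3SiH reduction; the east γ-lactone is made just before, by oxidative lactonisation of a benzyl-masked 1,4-diol.
2. The nine-membered keto-lactam is closed by high-dilution macrolactamisation (lactam N–C(=O) bond) of a seco amino acid; this is the key ring closure.
3. The seco amino acid comes from a sulfinimine Mannich union (C10–C11) of west methyl ketone 23 with east N-sulfinyl aldimine 34; 34 comes from a glutamic-acid-derived trityl lactone, with butenolide hydrogenation setting the east methyl.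
4. Ketone 23 comes from an Evans succinate syn-aldol/lactonisation (C4–C8) of imide 19 with aldehyde 11; 11 comes from a chirality-transferring Ireland–Claisen rearrangement.
5. Ring order: west γ-lactone → nine-membered lactam → east γ-lactone → azepanone.

**Assumption and labels:** atom labels follow the target SMILES from left to right: C1–C2 ethyl on C3; C4(–O5); west lactone O5–C6(=O)–C7(Me)–C8; C9 ketone; C10; C11(–N17); east lactone C12–C13–C14(Me)–C15(=O)–O16; azepanone N17–C18–C19–C20–C21–C22–C23(=O). The target is 3R,4S,7S,8R,11S,12S,14S,22S. Simple reagents (BnBr, MeI and the like) are not numbered. The route has not been run; stereochemical outcomes are predicted from standard models.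

**Route**

Step 1
Reactants: 1 oxepan-2-one (ε-caprolactone)
Product: 2 6-(benzyloxy)hexanoic acid
Conditions: KOH, BnBr, toluene, reflux; aq. HCl work-up
Reagents that add atoms: benzyl bromide BrCc1ccccc1; potassium hydroxide [K+].[OH-]
Why: Saponification of the lactone and in-situ Williamson etherification of the resulting alkoxide give the benzyl ether acid; no stereocentre is involved.

Step 2
Reactants: 3 (3E)-hex-3-en-2-one
Product: 4 (2R,3E)-hex-3-en-2-ol
Conditions: (S)-Me-CBS oxazaborolidine (10 mol%), catecholborane, toluene, −78 °C; MeOH, aq. NaOH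
Reagents that add atoms: none
Why: Corey–Bakshi–Shibata 1,2-reduction, in which the catalyst treats the alkenyl group as the large substituent and delivers hydride to give the (R)-carbinol (minor enantiomer is removed later as separable diastereomers).

Step 3
Reactants: 2 6-(benzyloxy)hexanoic acid; 4 (2R,3E)-hex-3-en-2-ol
Product: 5 (2R,3E)-hex-3-en-2-yl 6-(benzyloxy)hexanoate
Conditions: DCC, DMAP (cat.), CH2Cl2, 0 °C → rt
Reagents that add atoms: none
Why: Steglich esterification, which does not touch the carbinol configuration.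

Step 4
Reactants: 5 (2R,3E)-hex-3-en-2-yl 6-(benzyloxy)hexanoate
Product: 8 (2S,3S,4E)-2-[4-(benzyloxy)butyl]-3-ethylhex-4-enoic acid, via silyl ketene acetal 6 (not isolated), via trimethylsilyl ester 7 (not isolated)
Conditions: LiN(iPr)2, THF, −78 °C; Me3SiCl, Et3N; −78 → 60 °C; 1 M HCl
Reagents that add atoms: none
Why: Ireland–Claisen rearrangement, in which the kinetic enolate (chain cis to the allyloxy oxygen) reacts through a chair with the carbinol methyl equatorial, so the (R)-carbinol is transferred to C22 (S) and C3 with the anti relationship and a new (E)-alkene.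

Step 5
Reactants: 8 (2S,3S,4E)-2-[4-(benzyloxy)butyl]-3-ethylhex-4-enoic acid
Product: 9 tert-butyl (2S,3S,4E)-2-[4-(benzyloxy)butyl]-3-ethylhex-4-enoate
Conditions: Cl3CC(=NH)OtBu, BF3·OEt2 (cat.), cyclohexane–CH2Cl2, rt
Reagents that add atoms: tert-butyl 2,2,2-trichloroacetimidate CC(C)(C)OC(=N)C(Cl)(Cl)Cl
Why: Acid-catalysed imidate tert-butylation works without base, so the α-centre C22 is not epimerised.

Step 6
Reactants: 9 tert-butyl (2S,3S,4E)-2-[4-(benzyloxy)butyl]-3-ethylhex-4-enoate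
Product: 11 tert-butyl (2S,3R)-2-[4-(benzyloxy)butyl]-3-formylpentanoate, via ozonide 10 (not isolated)
Conditions: O3, CH2Cl2, −78 °C; then Me2S, −78 °C → rt
Reagents that add atoms: ozone [O-][O+]=O
Why: Ozonolysis with reductive work-up cuts the propenyl group down to the C4 aldehyde without touching C3 (the descriptor changes only by priority), and the aldehyde is used at once.

Step 7
Reactants: 12 (4R)-4-benzyl-3-propanoyl-1,3-oxazolidin-2-one; 13 tert-butyl bromoacetate
Product: 14 tert-butyl (3S)-4-[(4R)-4-benzyl-2-oxo-1,3-oxazolidin-3-yl]-3-methyl-4-oxobutanoate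
Conditions: NaN(SiMe3)2, THF, −78 °C; then 13, −78 → −40 °C
Reagents that add atoms: none
Why: Evans asymmetric alkylation, in which the chelated (Z)-sodium enolate is alkylated on the face away from the benzyl group and so sets C7 (S).

Step 8
Reactants: 14 tert-butyl (3S)-4-[(4R)-4-benzyl-2-oxo-1,3-oxazolidin-3-yl]-3-methyl-4-oxobutanoate
Product: 15 4-tert-butyl 1-methyl (2S)-2-methylbutanedioate
Conditions: MeMgBr, MeOH, THF, 0 °C; aq. NH4Cl
Reagents that add atoms: methanol CO
Why: Transesterification of the imide by bromomagnesium methoxide cleaves the exocyclic acyl group without epimerising C7 and leaves the tert-butyl ester.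

Step 9
Reactants: 15 4-tert-butyl 1-methyl (2S)-2-methylbutanedioate
Product: 16 (3S)-4-methoxy-3-methyl-4-oxobutanoic acid
Conditions: CF3CO2H, CH2Cl2, rt
Reagents that add atoms: none
Why: Acidolysis of the tert-butyl ester by alkyl–oxygen cleavage leaves the methyl ester and C7 intact.

Step 10
Reactants: 16 (3S)-4-methoxy-3-methyl-4-oxobutanoic acid; 17 (4R)-4-benzyl-1,3-oxazolidin-2-one
Product: 19 methyl (2S)-4-[(4R)-4-benzyl-2-oxo-1,3-oxazolidin-3-yl]-2-methyl-4-oxobutanoate, via mixed pivalic anhydride 18 (not isolated)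
Conditions: t-BuCOCl, Et3N, THF, −20 °C; then 17, LiCl, rt
Reagents that add atoms: none
Why: N-acylation of the oxazolidinone through the mixed anhydride takes place at the unhindered succinyl carbonyl.

Step 11
Reactants: 19 methyl (2S)-4-[(4R)-4-benzyl-2-oxo-1,3-oxazolidin-3-yl]-2-methyl-4-oxobutanoate; 11 tert-butyl (2S,3R)-2-[4-(benzyloxy)butyl]-3-formylpentanoate
Product: 21 tert-butyl (2S,3R)-2-[4-(benzyloxy)butyl]-3-{(2S,3R,4S)-3-[(4R)-4-benzyl-2-oxo-1,3-oxazolidine-3-carbonyl]-4-methyl-5-oxooxolan-2-yl}pentanoate, via syn-aldol adduct 20 (not isolated)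
Conditions: Bu2BOTf, iPr2NEt, CH2Cl2, −78 → 0 °C; 11, −78 → 0 °C; pH 7 buffer, MeOH, H2O2; then PPTS (cat.), CH2Cl2, 40 °C
Reagents that add atoms: none
Why: Evans syn-aldol of the succinate imide through the Zimmerman–Traxler chair of the (Z)-boron enolate sets C8 (R) and C4 (S) under auxiliary control, and the C4 hydroxyl then lactonises onto the methyl ester (not the hindered tert-butyl ester) to give the 4,8-trans, 7,8-cis lactone.

Step 12
Reactants: 21 the lactone imide from step 11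
Product: 22 tert-butyl (2S,3R)-2-[4-(benzyloxy)butyl]-3-{(2S,3R,4S)-3-[(ethylsulfanyl)carbonyl]-4-methyl-5-oxooxolan-2-yl}pentanoate
Conditions: EtSH, n-BuLi, THF, 0 °C; aq. NH4Cl
Reagents that add atoms: ethanethiol CCS
Why: Thiolysis of the imide by LiSEt removes the auxiliary by exocyclic cleavage, while the lactone and tert-butyl ester are inert to thiolate at 0 °C.

Step 13
Reactants: 22 the S-ethyl thioester from step 12
Product: 23 tert-butyl (2S,3R)-2-[4-(benzyloxy)butyl]-3-[(2S,3R,4S)-3-acetyl-4-methyl-5-oxooxolan-2-yl]pentanoate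
Conditions: MeZnI, PdCl2(PPh3)2 (5 mol%), toluene–THF, rt; aq. HCl
Reagents that add atoms: methylzinc iodide C[Zn]I
Why: Fukuyama coupling turns the thioester into the methyl ketone under neutral conditions, so C8 is not epimerised and the esters are untouched.

Step 14
Reactants: 24 (5S)-5-[(trityloxy)methyl]oxolan-2-one
Product: 25 (3R,5S)-3-methyl-5-[(trityloxy)methyl]oxolan-2-one
Conditions: LiN(iPr)2, THF, −78 °C; MeI
Reagents that add atoms: iodomethane CI
Why: Lactone enolate alkylation puts the methyl anti to the trityloxymethyl group, though this centre is erased in the next step.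

Step 15
Reactants: 25 (3R,5S)-3-methyl-5-[(trityloxy)methyl]oxolan-2-one
Product: 27 (5S)-3-methyl-5-[(trityloxy)methyl]furan-2(5H)-one, via α-phenylselanyl lactone 26 (not isolated)
Conditions: LiN(iPr)2, THF, −78 °C; PhSeBr; then H2O2, pyridine, CH2Cl2, 0 °C → rt
Reagents that add atoms: none
Why: α-Selenenylation followed by selenoxide syn-elimination into the ring gives the α-methyl butenolide.

Step 16
Reactants: 27 (5S)-3-methyl-5-[(trityloxy)methyl]furan-2(5H)-one
Product: 28 (3S,5S)-3-methyl-5-[(trityloxy)methyl]oxolan-2-one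
Conditions: H2 (1 atm), Rh/Al2O3, EtOAc, rt
Reagents that add atoms: none
Why: Heterogeneous hydrogenation adds to the face away from the trityloxymethyl group, giving the cis-3,5 lactone and setting C14 (S).

Step 17
Reactants: 28 (3S,5S)-3-methyl-5-[(trityloxy)methyl]oxolan-2-one
Product: 29 (2S,4S)-2-methyl-5-(trityloxy)pentane-1,4-diol
Conditions: LiAlH4, THF, 0 °C; H2O work-up
Reagents that add atoms: none
Why: Hydride reduction opens the lactone to the 1,4-diol, which masks the east lactone so that the later free C11 amine cannot undergo O→N acyl transfer.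

Step 18
Reactants: 29 (2S,4S)-2-methyl-5-(trityloxy)pentane-1,4-diol
Product: 30 (2S,4S)-1,4-bis(benzyloxy)-2-methyl-5-(trityloxy)pentane
Conditions: NaH, BnBr, Bu4NI (cat.), THF–DMF, 0 °C → rt
Reagents that add atoms: benzyl bromide BrCc1ccccc1
Why: Double Williamson etherification; no stereocentre is touched.

Step 19
Reactants: 30 (2S,4S)-1,4-bis(benzyloxy)-2-methyl-5-(trityloxy)pentane
Product: 31 (2S,4S)-2,5-bis(benzyloxy)-4-methylpentan-1-ol
Conditions: TsOH·H2O (cat.), MeOH–CH2Cl2, rt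
Reagents that add atoms: none
Why: Acid-catalysed detritylation transfers the trityl cation to methanol and leaves the benzyl ethers.

Step 20
Reactants: 31 (2S,4S)-2,5-bis(benzyloxy)-4-methylpentan-1-ol
Product: 32 (2S,4S)-2,5-bis(benzyloxy)-4-methylpentanal
Conditions: Dess–Martin periodinane, CH2Cl2, 0 °C → rt
Reagents that add atoms: none
Why: Dess–Martin oxidation is non-basic, so the α-benzyloxy aldehyde keeps its C12 configuration.

Step 21
Reactants: 32 (2S,4S)-2,5-bis(benzyloxy)-4-methylpentanal; 33 (R)-2-methylpropane-2-sulfinamide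
Product: 34 (R)-N-[(1E,2S,4S)-2,5-bis(benzyloxy)-4-methylpentylidene]-2-methylpropane-2-sulfinamide
Conditions: CuSO4 (anhydrous), CH2Cl2, rt
Reagents that add atoms: none
Why: Ellman condensation with CuSO4 as dehydrant gives the (E)-N-sulfinyl aldimine without epimerising C12.

Step 22
Reactants: 23 the west methyl ketone; 34 the east N-sulfinyl aldimine
Product: 36 tert-butyl (2S,3R)-2-[4-(benzyloxy)butyl]-3-[(2S,3R,4S)-3-{(3S,4S,6S)-4,7-bis(benzyloxy)-6-methyl-3-[(R)-tert-butylsulfinylamino]heptanoyl}-4-methyl-5-oxooxolan-2-yl]pentanoate, via lithium enolate 35 (not isolated)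
Conditions: LiN(SiMe3)2, THF, −78 °C; then 34, −78 °C; aq. NH4Cl
Reagents that add atoms: none
Why: Sulfinimine Mannich addition of the kinetic methyl-ketone enolate through a six-membered chair with lithium bridging the enolate and sulfinyl oxygens, in which the (R)-sulfinyl group directs attack to give C11 (S), syn to the C12 benzyloxy group.

Step 23
Reactants: 36 the Mannich adduct
Product: 37 (2S,3R)-3-{(2S,3R,4S)-3-[(3S,4S,6S)-3-amino-4,7-bis(benzyloxy)-6-methylheptanoyl]-4-methyl-5-oxooxolan-2-yl}-2-[4-(benzyloxy)butyl]pentanoic acid hydrochloride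
Conditions: HCl (4 M in dioxane), CH2Cl2, 0 °C → rt
Reagents that add atoms: hydrogen chloride Cl
Why: Acidolysis removes the N-sulfinyl group and the tert-butyl ester in one operation, while the benzyl ethers, lactone and ketone survive.

Step 24
Reactants: 37 the seco amino acid hydrochloride
Product: 39 nine-membered lactam (N17–C23 amide closed; 4-(benzyloxy)butyl on C22; (1S,3S)-1,4-bis(benzyloxy)-3-methylbutyl on C11; 3R,4S,7S,8R,11S,22S), via acyl azide 38 (not isolated)
Conditions: (PhO)2P(O)N3, NaHCO3, DMF (1 mM), 0 °C → rt, 3 d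
Reagents that add atoms: none
Why: High-dilution macrolactamisation (Shioiri conditions), in which the primary amine attacks the activated C23 carboxyl to close the nine-membered ring, with no new stereocentre and little risk to C22.

Step 25
Reactants: 39 the nine-membered lactam
Product: 40 triol (hydroxyls at C12/C15/C18 in place of the three benzyl ethers of 39)
Conditions: H2 (1 atm), Pd(OH)2/C, EtOAc–EtOH, rt
Reagents that add atoms: none
Why: Hydrogenolysis removes the three benzyl ethers and leaves the ketone, lactam and lactone.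

Step 26
Reactants: 40 the triol
Product: 42 lactone aldehyde (east (3S,5S)-lactone on C11; 4-oxobutyl on C22; secondary lactam), via lactol aldehyde 41 (not isolated)
Conditions: TEMPO (cat.), PhI(OAc)2, CH2Cl2, rt
Reagents that add atoms: none
Why: TEMPO-mediated oxidative lactonisation, in which both primary alcohols go to aldehydes while the secondary C12 hydroxyl is left to trap the C15 aldehyde as a lactol that is oxidised on to the γ-lactone; no stereocentre is touched.

Step 27
Reactants: 42 the lactone aldehyde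
Product: 44 target, via cyclic N-acyl hemiaminal 43 (not isolated)
Conditions: CF3CO2H, CH2Cl2, 0 °C → rt; then Et3SiH
Reagents that add atoms: none
Why: Intramolecular reductive amidation, in which acid condenses the lactam N–H with the C18 aldehyde to an N-acyliminium ion that Et3SiH reduces, closing the azepanone without creating a stereocentre.

**Compound list**

1 | oxepan-2-one (ε-caprolactone) | O=C1CCCCCO1 | starting material
2 | 6-(benzyloxy)hexanoic acid | OC(=O)CCCCCOCc1ccccc1 | intermediate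
3 | (3E)-hex-3-en-2-one | CC/C=C/C(C)=O | starting material
4 | (2R,3E)-hex-3-en-2-ol | C[C@@H](O)/C=C/CC | intermediate
5 | (2R,3E)-hex-3-en-2-yl 6-(benzyloxy)hexanoate | C[C@@H](OC(=O)CCCCCOCc1ccccc1)/C=C/CC | intermediate
6 | O-trimethylsilyl ketene acetal of 5 (chain cis to the allyloxy oxygen) | C[C@@H](O/C(O[Si](C)(C)C)=C\CCCCOCc1ccccc1)/C=C/CC | intermediate
7 | trimethylsilyl (2S,3S,4E)-2-[4-(benzyloxy)butyl]-3-ethylhex-4-enoate | C[Si](C)(C)OC(=O)[C@@H](CCCCOCc1ccccc1)[C@@H](CC)/C=C/C | intermediate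
8 | (2S,3S,4E)-2-[4-(benzyloxy)butyl]-3-ethylhex-4-enoic acid | OC(=O)[C@@H](CCCCOCc1ccccc1)[C@@H](CC)/C=C/C | intermediate
9 | tert-butyl (2S,3S,4E)-2-[4-(benzyloxy)butyl]-3-ethylhex-4-enoate | CC(C)(C)OC(=O)[C@@H](CCCCOCc1ccccc1)[C@@H](CC)/C=C/C | intermediate
10 | tert-butyl (2S,3R)-2-[4-(benzyloxy)butyl]-3-(5-methyl-1,2,4-trioxolan-3-yl)pentanoate | CC(C)(C)OC(=O)[C@@H](CCCCOCc1ccccc1)[C@@H](CC)C1OOC(C)O1 | intermediate
11 | tert-butyl (2S,3R)-2-[4-(benzyloxy)butyl]-3-formylpentanoate | CC(C)(C)OC(=O)[C@@H](CCCCOCc1ccccc1)[C@@H](CC)C=O | intermediate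
12 | (4R)-4-benzyl-3-propanoyl-1,3-oxazolidin-2-one | CCC(=O)N1[C@H](Cc2ccccc2)COC1=O | starting material
13 | tert-butyl bromoacetate | CC(C)(C)OC(=O)CBr | starting material
14 | tert-butyl (3S)-4-[(4R)-4-benzyl-2-oxo-1,3-oxazolidin-3-yl]-3-methyl-4-oxobutanoate | CC(C)(C)OC(=O)C[C@H](C)C(=O)N1[C@H](Cc2ccccc2)COC1=O | intermediate
15 | 4-tert-butyl 1-methyl (2S)-2-methylbutanedioate | COC(=O)[C@@H](C)CC(=O)OC(C)(C)C | intermediate
16 | (3S)-4-methoxy-3-methyl-4-oxobutanoic acid | COC(=O)[C@@H](C)CC(=O)O | intermediate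
17 | (4R)-4-benzyl-1,3-oxazolidin-2-one | O=C1N[C@H](Cc2ccccc2)CO1 | starting material
18 | mixed anhydride of 16 with pivalic acid | COC(=O)[C@@H](C)CC(=O)OC(=O)C(C)(C)C | intermediate
19 | methyl (2S)-4-[(4R)-4-benzyl-2-oxo-1,3-oxazolidin-3-yl]-2-methyl-4-oxobutanoate | COC(=O)[C@@H](C)CC(=O)N1[C@H](Cc2ccccc2)COC1=O | intermediate
20 | tert-butyl (2S,3R)-2-[4-(benzyloxy)butyl]-3-{(1S,2R,3S)-2-[(4R)-4-benzyl-2-oxo-1,3-oxazolidine-3-carbonyl]-1-hydroxy-4-methoxy-3-methyl-4-oxobutyl}pentanoate | CC(C)(C)OC(=O)[C@@H](CCCCOCc1ccccc1)[C@@H](CC)[C@H](O)[C@@H]([C@H](C)C(=O)OC)C(=O)N1[C@H](Cc2ccccc2)COC1=O | intermediate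
21 | tert-butyl (2S,3R)-2-[4-(benzyloxy)butyl]-3-{(2S,3R,4S)-3-[(4R)-4-benzyl-2-oxo-1,3-oxazolidine-3-carbonyl]-4-methyl-5-oxooxolan-2-yl}pentanoate | CC(C)(C)OC(=O)[C@@H](CCCCOCc1ccccc1)[C@@H](CC)[C@@H]2OC(=O)[C@@H](C)[C@H]2C(=O)N1[C@H](Cc3ccccc3)COC1=O | intermediate
22 | tert-butyl (2S,3R)-2-[4-(benzyloxy)butyl]-3-{(2S,3R,4S)-3-[(ethylsulfanyl)carbonyl]-4-methyl-5-oxooxolan-2-yl}pentanoate | CC(C)(C)OC(=O)[C@@H](CCCCOCc1ccccc1)[C@@H](CC)[C@@H]1OC(=O)[C@@H](C)[C@H]1C(=O)SCC | intermediate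
23 | tert-butyl (2S,3R)-2-[4-(benzyloxy)butyl]-3-[(2S,3R,4S)-3-acetyl-4-methyl-5-oxooxolan-2-yl]pentanoate | CC(C)(C)OC(=O)[C@@H](CCCCOCc1ccccc1)[C@@H](CC)[C@@H]1OC(=O)[C@@H](C)[C@H]1C(C)=O | intermediate
24 | (5S)-5-[(trityloxy)methyl]oxolan-2-one | O=C1CC[C@@H](COC(c2ccccc2)(c2ccccc2)c2ccccc2)O1 | starting material
25 | (3R,5S)-3-methyl-5-[(trityloxy)methyl]oxolan-2-one | O=C1[C@H](C)C[C@@H](COC(c2ccccc2)(c2ccccc2)c2ccccc2)O1 | intermediate
26 | (3R,5S)-3-methyl-3-(phenylselanyl)-5-[(trityloxy)methyl]oxolan-2-one | O=C1[C@](C)([Se]c2ccccc2)C[C@@H](COC(c2ccccc2)(c2ccccc2)c2ccccc2)O1 | intermediate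
27 | (5S)-3-methyl-5-[(trityloxy)methyl]furan-2(5H)-one | O=C1C(C)=C[C@@H](COC(c2ccccc2)(c2ccccc2)c2ccccc2)O1 | intermediate
28 | (3S,5S)-3-methyl-5-[(trityloxy)methyl]oxolan-2-one | O=C1[C@@H](C)C[C@@H](COC(c2ccccc2)(c2ccccc2)c2ccccc2)O1 | intermediate
29 | (2S,4S)-2-methyl-5-(trityloxy)pentane-1,4-diol | OC[C@@H](C)C[C@H](O)COC(c1ccccc1)(c1ccccc1)c1ccccc1 | intermediate
30 | (2S,4S)-1,4-bis(benzyloxy)-2-methyl-5-(trityloxy)pentane | c1ccccc1COC[C@@H](C)C[C@H](OCc1ccccc1)COC(c1ccccc1)(c1ccccc1)c1ccccc1 | intermediate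
31 | (2S,4S)-2,5-bis(benzyloxy)-4-methylpentan-1-ol | OC[C@@H](OCc1ccccc1)C[C@H](C)COCc1ccccc1 | intermediate
32 | (2S,4S)-2,5-bis(benzyloxy)-4-methylpentanal | O=C[C@@H](OCc1ccccc1)C[C@H](C)COCc1ccccc1 | intermediate
33 | (R)-2-methylpropane-2-sulfinamide | CC(C)(C)[S@@](=O)N | starting material
34 | (R)-N-[(1E,2S,4S)-2,5-bis(benzyloxy)-4-methylpentylidene]-2-methylpropane-2-sulfinamide | CC(C)(C)[S@@](=O)/N=C/[C@@H](OCc1ccccc1)C[C@H](C)COCc1ccccc1 | intermediate
35 | lithium enolate of 23 (methyl side) | CC(C)(C)OC(=O)[C@@H](CCCCOCc1ccccc1)[C@@H](CC)[C@@H]1OC(=O)[C@@H](C)[C@H]1C(=C)O[Li] | intermediate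
36 | tert-butyl (2S,3R)-2-[4-(benzyloxy)butyl]-3-[(2S,3R,4S)-3-{(3S,4S,6S)-4,7-bis(benzyloxy)-6-methyl-3-[(R)-tert-butylsulfinylamino]heptanoyl}-4-methyl-5-oxooxolan-2-yl]pentanoate | CC(C)(C)OC(=O)[C@@H](CCCCOCc1ccccc1)[C@@H](CC)[C@@H]1OC(=O)[C@@H](C)[C@H]1C(=O)C[C@H](N[S@](=O)C(C)(C)C)[C@@H](OCc1ccccc1)C[C@H](C)COCc1ccccc1 | intermediate
37 | (2S,3R)-3-{(2S,3R,4S)-3-[(3S,4S,6S)-3-amino-4,7-bis(benzyloxy)-6-methylheptanoyl]-4-methyl-5-oxooxolan-2-yl}-2-[4-(benzyloxy)butyl]pentanoic acid hydrochloride | OC(=O)[C@@H](CCCCOCc1ccccc1)[C@@H](CC)[C@@H]1OC(=O)[C@@H](C)[C@H]1C(=O)C[C@H](N)[C@@H](OCc1ccccc1)C[C@H](C)COCc1ccccc1.Cl | intermediate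
38 | acyl azide of 37 (C23 carbonyl azide; free C11 amine) | [N-]=[N+]=NC(=O)[C@@H](CCCCOCc1ccccc1)[C@@H](CC)[C@@H]1OC(=O)[C@@H](C)[C@H]1C(=O)C[C@H](N)[C@@H](OCc1ccccc1)C[C@H](C)COCc1ccccc1 | intermediate
39 | nine-membered lactam (N17–C23 amide; 4-(benzyloxy)butyl on C22; (1S,3S)-1,4-bis(benzyloxy)-3-methylbutyl on C11; 3R,4S,7S,8R,11S,22S) | CC[C@H]1[C@@H]2OC(=O)[C@@H](C)[C@H]2C(=O)C[C@@H]([C@@H](OCc3ccccc3)C[C@H](C)COCc3ccccc3)NC(=O)[C@H]1CCCCOCc1ccccc1 | intermediate
40 | triol (OH in place of each OBn of 39) | CC[C@H]1[C@@H]2OC(=O)[C@@H](C)[C@H]2C(=O)C[C@@H]([C@@H](O)C[C@H](C)CO)NC(=O)[C@H]1CCCCO | intermediate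
41 | lactol aldehyde (east ring as 2-hydroxyoxolane; 4-oxobutyl on C22) | CC[C@H]1[C@@H]2OC(=O)[C@@H](C)[C@H]2C(=O)C[C@@H]([C@@H]2C[C@H](C)C(O)O2)NC(=O)[C@H]1CCCC=O | intermediate
42 | lactone aldehyde (east (3S,5S)-lactone on C11; 4-oxobutyl on C22; secondary lactam) | CC[C@H]1[C@@H]2OC(=O)[C@@H](C)[C@H]2C(=O)C[C@@H]([C@@H]2C[C@H](C)C(=O)O2)NC(=O)[C@H]1CCCC=O | intermediate
43 | cyclic N-acyl hemiaminal (18-hydroxy derivative of the target) | CC[C@H]1[C@@H]2OC(=O)[C@@H](C)[C@H]2C(=O)C[C@@H]([C@@H]2C[C@H](C)C(=O)O2)N2C(O)CCC[C@@H]1C2=O | intermediate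
44 | target | CC[C@H]1[C@@H]2OC(=O)[C@@H](C)[C@H]2C(=O)C[C@@H]([C@@H]2C[C@H](C)C(=O)O2)N2CCCC[C@@H]1C2=O | target

**Totals and risks**

Total step count: 27.
Longest linear sequence: 14 steps (1, 3, 4, 5, 6, 11, 12, 13, 22, 23, 24, 25, 26, 27 from ε-caprolactone; the east branch 14–21 followed by 22–27 is also 14). The other branches are step 2 and steps 7–10.

The three steps most likely to fail:

Step 24, the nine-membered macrolactamisation, may be defeated by ring strain and oligomerisation. The fallback closes the same ring by ring-closing metathesis on a preformed amide; it sets out from thioester 22 and aldehyde 32 and comes back at lactam 39. Fukuyama reduction of 22 (Et3SiH, Pd/C) gives the aldehyde F1, Wittig methylenation (Ph3P=CH2) gives the vinyl lactone F2, and CF3CO2H gives the acid F3. Vinylmagnesium bromide adds to the sulfinimine F15 (from 32 and the (S)-sulfinamide F14, under the conditions of step 21) to give the allylic sulfinamide F4, and HCl in dioxane gives the allylic amine hydrochloride F5. Coupling of F3 with F5 (EDC·HCl, HOAt, iPr2NEt) gives the diene amide F6. The second-generation Grubbs catalyst closes the ring as the (Z)-cycloalkene lactam F7. A Wacker oxidation (PdCl2, CuCl, O2, DMF–H2O), directed to C9 by the allylic amide nitrogen, then gives 39.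

Step 27, the azepanone closure, may suffer from silane reduction of the aldehyde or from a lactam geometry that keeps N–H away from C18. The fallback replaces the N-acyliminium reduction by a neutral lactim-ether N-alkylation; it sets out from 42 and comes back at 44. NaBH(OAc)3 reduces only the aldehyde to the primary alcohol F8, and I2, PPh3 and imidazole give the iodide F9. Me3OBF4 O-methylates the lactam to the lactim ether F10. On warming with NaI in MeCN the imidate nitrogen displaces the iodide and the O-methyl group is lost, which gives 44.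

Step 22, the sulfinimine Mannich reaction, may give poor C11 selectivity if the C12 benzyloxy group opposes the sulfinyl group, and any deprotonation at C8 instead of the methyl group would open the west lactone by β-elimination. The fallback introduces nitrogen by conjugate addition under substrate control; it sets out from ketone 23 and aldehyde 32 and comes back at 37. Aldol addition of the lithium enolate of 23 to 32 gives the β-hydroxy ketone F11, and MsCl with Et3N then DBU gives the (E)-enone F12. Addition of tert-butyl carbamate catalysed by PdCl2(MeCN)2, expected syn to the C12 benzyloxy group with separable epimers, gives the carbamate F13. HCl in dioxane removes the Boc group and the tert-butyl ester to give 37.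

Further compounds

F1 | step 24 | tert-butyl (2S,3R)-2-[4-(benzyloxy)butyl]-3-[(2S,3R,4S)-3-formyl-4-methyl-5-oxooxolan-2-yl]pentanoate | CC(C)(C)OC(=O)[C@@H](CCCCOCc1ccccc1)[C@@H](CC)[C@@H]1OC(=O)[C@@H](C)[C@H]1C=O
F2 | step 24 | vinyl lactone tert-butyl ester (23 with vinyl in place of acetyl) | CC(C)(C)OC(=O)[C@@H](CCCCOCc1ccccc1)[C@@H](CC)[C@@H]1OC(=O)[C@@H](C)[C@H]1C=C
F3 | step 24 | vinyl lactone carboxylic acid (free C23 acid of F2) | OC(=O)[C@@H](CCCCOCc1ccccc1)[C@@H](CC)[C@@H]1OC(=O)[C@@H](C)[C@H]1C=C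
F4 | step 24 | (S)-N-[(3S,4S,6S)-4,7-bis(benzyloxy)-6-methylhept-1-en-3-yl]-2-methylpropane-2-sulfinamide | C=C[C@H](N[S@@](=O)C(C)(C)C)[C@@H](OCc1ccccc1)C[C@H](C)COCc1ccccc1
F5 | step 24 | (3S,4S,6S)-4,7-bis(benzyloxy)-6-methylhept-1-en-3-amine hydrochloride | C=C[C@H](N)[C@@H](OCc1ccccc1)C[C@H](C)COCc1ccccc1.Cl
F6 | step 24 | secondary amide of F3 with F5 (acyclic diene) | C=C[C@H](NC(=O)[C@@H](CCCCOCc1ccccc1)[C@@H](CC)[C@@H]1OC(=O)[C@@H](C)[C@H]1C=C)[C@@H](OCc1ccccc1)C[C@H](C)COCc1ccccc1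
F7 | step 24 | nine-membered (Z)-C9=C10 cycloalkene lactam (39 with CH=CH in place of C(=O)CH2) | CC[C@H]1[C@@H]2OC(=O)[C@@H](C)[C@H]2/C=C\[C@@H]([C@@H](OCc3ccccc3)C[C@H](C)COCc3ccccc3)NC(=O)[C@H]1CCCCOCc1ccccc1
F8 | step 27 | primary alcohol (42 with 4-hydroxybutyl on C22) | CC[C@H]1[C@@H]2OC(=O)[C@@H](C)[C@H]2C(=O)C[C@@H]([C@@H]2C[C@H](C)C(=O)O2)NC(=O)[C@H]1CCCCO
F9 | step 27 | primary iodide (42 with 4-iodobutyl on C22) | CC[C@H]1[C@@H]2OC(=O)[C@@H](C)[C@H]2C(=O)C[C@@H]([C@@H]2C[C@H](C)C(=O)O2)NC(=O)[C@H]1CCCCI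
F10 | step 27 | O-methyl lactim ether of F9 | CC[C@H]1[C@@H]2OC(=O)[C@@H](C)[C@H]2C(=O)C[C@@H]([C@@H]2C[C@H](C)C(=O)O2)N=C(OC)[C@H]1CCCCI
F11 | step 22 | β-hydroxy ketone from 23 and 32 (C11 carbinol, both epimers) | CC(C)(C)OC(=O)[C@@H](CCCCOCc1ccccc1)[C@@H](CC)[C@@H]1OC(=O)[C@@H](C)[C@H]1C(=O)CC(O)[C@@H](OCc1ccccc1)C[C@H](C)COCc1ccccc1
F12 | step 22 | (E)-C10=C11 enone | CC(C)(C)OC(=O)[C@@H](CCCCOCc1ccccc1)[C@@H](CC)[C@@H]1OC(=O)[C@@H](C)[C@H]1C(=O)/C=C/[C@@H](OCc1ccccc1)C[C@H](C)COCc1ccccc1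
F13 | step 22 | N-Boc β-amino ketone (36 with tert-butoxycarbonyl in place of tert-butylsulfinyl) | CC(C)(C)OC(=O)[C@@H](CCCCOCc1ccccc1)[C@@H](CC)[C@@H]1OC(=O)[C@@H](C)[C@H]1C(=O)C[C@H](NC(=O)OC(C)(C)C)[C@@H](OCc1ccccc1)C[C@H](C)COCc1ccccc1
F14 | step 24 | (S)-2-methylpropane-2-sulfinamide | CC(C)(C)[S@](=O)N
F15 | step 24 | (S)-N-[(1E,2S,4S)-2,5-bis(benzyloxy)-4-methylpentylidene]-2-methylpropane-2-sulfinamide | CC(C)(C)[S@](=O)/N=C/[C@@H](OCc1ccccc1)C[C@H](C)COCc1ccccc1
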